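## Retrosynthetic overview

1. Target 25 ← tris-silyl macrolide 24 by global desilylation.
2. 24 ← hydroxy dihydropyranone 21 in one base-triggered operation: C19–O attacks the δ-lactone carbonyl (closing the 20-membered lactone) and the released C5 alkoxide displaces C6–Cl (closing the trans-epoxide).
3. 21 ← chlorohydrin 17 by acrylation and ring-closing metathesis (the temporary pyranone fixes the Z-alkene); 17 ← aldehyde 12 by α-chlorination (sets C6) and γ-silyloxyallylstannane addition (sets C4 and C5).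
4. 12 ← ω-pentadecalactone (C5–C19), N-methoxy-N-methylacetamide (C20–C21) and (R)-propylene oxide (C22–C24); C19 by Noyori hydrogenation, C21 by 1,3-syn reduction.
5. Ring order: temporary dihydropyranone first, then macrolactone and epoxide together.

Assumption: macrolide numbering is used throughout (C1 lactone carbonyl, C2=C3 Z-alkene, C4 carbinol, C5/C6 epoxide, C7–C18 CH2, C19 lactone carbinol, C20–C24 side chain); the target is (2Z,4R,5S,6S,19S,21R,23R), and CIP letters of intermediates change where protecting groups change priorities.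

## Route

Step 1
Reactants: 1 ω-pentadecalactone (oxacyclohexadecan-2-one); 2 N-methoxy-N-methylacetamide
Product: 4 17-hydroxy-N-methoxy-N-methyl-3-oxoheptadecanamide, via lithium enolate 3 (not isolated)
Conditions: 2 (2.5 equiv), LiN(iPr)2 (2.5 equiv), THF, −78 °C; then 1, −78 → −20 °C; aq NH4Cl
Reagents that add atoms: none
Why: Claisen-type acylation of the amide enolate by the lactone opens the ring and gives the whole C5–C21 chain with the primary alcohol (C5) and the β-keto Weinreb amide (C19–C21) already differentiated, the excess enolate deprotonating the product so that it is not attacked again.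

Step 2
Reactants: 4 17-hydroxy-N-methoxy-N-methyl-3-oxoheptadecanamide
Product: 5 (3S)-3,17-dihydroxy-N-methoxy-N-methylheptadecanamide
Conditions: RuCl2[(S)-BINAP] (1 mol %), H2 (50 bar), MeOH, 50 °C
Reagents that add atoms: none
Why: Noyori asymmetric hydrogenation of a β-keto carbonyl compound, the ketone/amide chelate on the (S)-BINAP ruthenium hydride giving the (S)-carbinol (C19) in the same sense as methyl acetoacetate gives the (S)-alcohol.

Step 3
Reactants: 5 (3S)-3,17-dihydroxy-N-methoxy-N-methylheptadecanamide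
Product: 6 (3S)-N-methoxy-N-methyl-3,17-bis(triethylsilyloxy)heptadecanamide
Conditions: Et3SiCl (2.4 equiv), imidazole, DMF, 0 °C → rt
Reagents that add atoms: chlorotriethylsilane, CC[Si](Cl)(CC)CC
Why: routine silylation, the secondary TES ether being the one temporary group at C19–O and the primary TES ether being set up for direct oxidation in step 7.

Step 4
Reactants: 6 (3S)-N-methoxy-N-methyl-3,17-bis(triethylsilyloxy)heptadecanamide; 7 (R)-propylene oxide [(2R)-2-methyloxirane]
Product: 9 (2R,6S)-2-hydroxy-6,20-bis(triethylsilyloxy)icosan-4-one, via dilithio reagent 8 (not isolated)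
Conditions: 7 (3 equiv), Li powder (5.6 equiv), 4,4′-di-tert-butylbiphenyl (10 mol %), THF, −78 °C; then 6, −78 → −40 °C; aq NH4Cl
Reagents that add atoms: none
Why: reductive lithiation cleaves the primary C–O bond of the epoxide to LiCH2CH(OLi)CH3 without touching the stereocentre (C23), and this β-oxido organolithium adds once to the Weinreb amide through the stable N,O-chelated tetrahedral adduct (Weinreb ketone synthesis).

Step 5
Reactants: 9 (2R,6S)-2-hydroxy-6,20-bis(triethylsilyloxy)icosan-4-one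
Product: 10 (2R,4R,6S)-6,20-bis(triethylsilyloxy)icosane-2,4-diol
Conditions: Et2BOMe (1.1 equiv), THF/MeOH 4:1, −78 °C; NaBH4; AcOH, then MeOH co-evaporation
Reagents that add atoms: none
Why: Narasaka–Prasad reduction, external hydride adding axially to the boron chelate of the β-hydroxy ketone to give the 1,3-syn diol (C21 syn to C23), which completes the all-syn C19/C21/C23 array.

Step 6
Reactants: 10 (2R,4R,6S)-6,20-bis(triethylsilyloxy)icosane-2,4-diol
Product: 11 (2R,4R,6S)-2,4-bis(tert-butyldimethylsilyloxy)-6,20-bis(triethylsilyloxy)icosane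
Conditions: tBuMe2SiOTf (2.5 equiv), 2,6-lutidine, CH2Cl2, −78 → 0 °C
Reagents that add atoms: tert-butyldimethylsilyl trifluoromethanesulfonate, CC(C)(C)[Si](C)(C)OS(=O)(=O)C(F)(F)F
Why: silylation of the two secondary alcohols under conditions that leave TES ethers intact.

Step 7
Reactants: 11 (2R,4R,6S)-2,4-bis(tert-butyldimethylsilyloxy)-6,20-bis(triethylsilyloxy)icosane
Product: 12 (15S,17R,19R)-17,19-bis(tert-butyldimethylsilyloxy)-15-(triethylsilyloxy)icosanal
Conditions: (COCl)2, DMSO, CH2Cl2, −78 → −35 °C; then Et3N, −78 °C → rt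
Reagents that add atoms: none
Why: Swern oxidation in which the chlorosulfonium salt cleaves and oxidises only the primary TES ether, secondary TES and TBS ethers surviving, so the C5 aldehyde appears without a separate deprotection.

Step 8
Reactants: 13 allyl tert-butyldimethylsilyl ether
Product: 15 (Z)-tributyl[3-(tert-butyldimethylsilyloxy)prop-2-en-1-yl]stannane, via lithiated ether 14 (not isolated)
Conditions: sec-BuLi, THF/HMPA, −78 °C; then Bu3SnCl, −78 °C
Reagents that add atoms: tributyltin chloride, CCCC[Sn](Cl)(CCCC)CCCC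
Why: allylic deprotonation gives the oxygen-coordinated (Z)-allyl anion, which is stannylated at the carbon remote from oxygen to the (Z)-γ-silyloxyallylstannane.

Step 9
Reactants: 12 (15S,17R,19R)-17,19-bis(tert-butyldimethylsilyloxy)-15-(triethylsilyloxy)icosanal; 15 (Z)-tributyl[3-(tert-butyldimethylsilyloxy)prop-2-en-1-yl]stannane
Product: 17 (3R,4S,5R,18S,20R,22R)-3,20,22-tris(tert-butyldimethylsilyloxy)-5-chloro-18-(triethylsilyloxy)tricos-1-en-4-ol, via chloro aldehyde 16 (not isolated)
Conditions: N-chlorosuccinimide (1.05 equiv), (2S,5S)-2,5-diphenylpyrrolidine (10 mol %), CH2Cl2, 0 °C; then 15 (1.6 equiv), BF3·OEt2 (2.2 equiv), −78 °C; aq NaHCO3, KF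
Reagents that add atoms: N-chlorosuccinimide, O=C1CCC(=O)N1Cl
Why: enamine-catalysed α-chlorination sets C6 as the (R)-chloride (the catalyst antipode is chosen for this sense), after which Lewis-acid allylstannation through an open transition state gives 4,5-syn and Cornforth (polar Felkin–Anh) addition to the α-chloro aldehyde gives 5,6-anti, so C4 and C5 follow from C6.

Step 10
Reactants: 17 (3R,4S,5R,18S,20R,22R)-3,20,22-tris(tert-butyldimethylsilyloxy)-5-chloro-18-(triethylsilyloxy)tricos-1-en-4-ol; 18 acryloyl chloride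
Product: 19 (3R,4S,5R,18S,20R,22R)-3,20,22-tris(tert-butyldimethylsilyloxy)-5-chloro-18-(triethylsilyloxy)tricos-1-en-4-yl acrylate
Conditions: 18 (3 equiv), iPr2NEt, CH2Cl2, −20 → 0 °C
Reagents that add atoms: none
Why: O-acylation of the only free hydroxyl (C5–OH), the tertiary amine being too weak to close the chlorohydrin.

Step 11
Reactants: 19 (3R,4S,5R,18S,20R,22R)-3,20,22-tris(tert-butyldimethylsilyloxy)-5-chloro-18-(triethylsilyloxy)tricos-1-en-4-yl acrylate
Product: 21 (5R,6S)-5-(tert-butyldimethylsilyloxy)-6-[(1R,14S,16S,18R)-16,18-bis(tert-butyldimethylsilyloxy)-1-chloro-14-hydroxynonadecyl]-5,6-dihydro-2H-pyran-2-one, via triethylsilyl ether 20 (not isolated)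
Conditions: second-generation Hoveyda–Grubbs catalyst RuCl2(H2IMes)(=CH-C6H4-2-OiPr) (7 mol %), CH2Cl2 (5 mM), 40 °C; then MeOH, pyridinium p-toluenesulfonate (0.3 equiv), 0 °C → rt
Reagents that add atoms: none
Why: ring-closing metathesis of the acrylate onto the C3 vinyl group gives the dihydropyranone, which locks C2=C3 cis, and mild acidic methanolysis then removes only the secondary TES ether to free C19–OH.

Step 12
Reactants: 21 (5R,6S)-5-(tert-butyldimethylsilyloxy)-6-[(1R,14S,16S,18R)-16,18-bis(tert-butyldimethylsilyloxy)-1-chloro-14-hydroxynonadecyl]-5,6-dihydro-2H-pyran-2-one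
Product: 24 (2Z,4R,5R,6S,19S,21S,23R)-4,21,23-tris(tert-butyldimethylsilyloxy)-5,6-epoxytetracos-2-en-19-olide, via sodium alkoxide 22 (not isolated), via ring-expanded chlorohydrin alkoxide 23 (not isolated)
Conditions: NaN(SiMe3)2 (1.05 equiv), THF (0.5 mM), −78 → 0 °C; pH 7 buffer
Reagents that add atoms: none
Why: Proposed new method: the C19 alkoxide attacks the δ-lactone carbonyl in a reversible ring-expanding translactonization, and the C5 alkoxide thus released, anti-periplanar to C6–Cl, closes the trans-epoxide by irreversible 3-exo-tet SN2 (inversion at C6, retention at C4, C5 and C19), which pulls the equilibrium to the 20-membered lactone so that both rings form in one operation with the Z-alkene inherited from the pyranone; the closest known reactions are alkoxide opening of lactones bearing a vicinal leaving group to give epoxy esters and alkoxide-mediated ring-expanding translactonizations.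

Step 13
Reactants: 24 (2Z,4R,5R,6S,19S,21S,23R)-4,21,23-tris(tert-butyldimethylsilyloxy)-5,6-epoxytetracos-2-en-19-olide
Product: 25 (2Z,4R,5S,6S,19S,21R,23R)-5,6-epoxy-4,21,23-trihydroxytetracos-2-en-19-olide
Conditions: HF·pyridine, pyridine, THF, 0 °C → rt
Reagents that add atoms: none
Why: buffered fluoride cleavage of the three TBS ethers touches no stereocentre and avoids the alkoxide conditions that would cause Payne rearrangement or translactonization to the butenolide.

## Compound list

1 | ω-pentadecalactone (oxacyclohexadecan-2-one) | O=C1CCCCCCCCCCCCCCO1 | starting material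
2 | N-methoxy-N-methylacetamide | CC(=O)N(C)OC | starting material
3 | lithium enolate of N-methoxy-N-methylacetamide | [Li]OC(=C)N(C)OC | intermediate (not isolated)
4 | 17-hydroxy-N-methoxy-N-methyl-3-oxoheptadecanamide | OCCCCCCCCCCCCCCC(=O)CC(=O)N(C)OC | intermediate
5 | (3S)-3,17-dihydroxy-N-methoxy-N-methylheptadecanamide | OCCCCCCCCCCCCCC[C@H](O)CC(=O)N(C)OC | intermediate
6 | (3S)-N-methoxy-N-methyl-3,17-bis(triethylsilyloxy)heptadecanamide | CC[Si](CC)(CC)OCCCCCCCCCCCCCC[C@H](O[Si](CC)(CC)CC)CC(=O)N(C)OC | intermediate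
7 | (R)-propylene oxide [(2R)-2-methyloxirane] | C[C@@H]1CO1 | starting material
8 | lithium (2R)-1-lithiopropan-2-olate | C[C@@H](O[Li])C[Li] | intermediate (not isolated)
9 | (2R,6S)-2-hydroxy-6,20-bis(triethylsilyloxy)icosan-4-one | C[C@@H](O)CC(=O)C[C@@H](O[Si](CC)(CC)CC)CCCCCCCCCCCCCCO[Si](CC)(CC)CC | intermediate
10 | (2R,4R,6S)-6,20-bis(triethylsilyloxy)icosane-2,4-diol | C[C@@H](O)C[C@@H](O)C[C@@H](O[Si](CC)(CC)CC)CCCCCCCCCCCCCCO[Si](CC)(CC)CC | intermediate
11 | (2R,4R,6S)-2,4-bis(tert-butyldimethylsilyloxy)-6,20-bis(triethylsilyloxy)icosane | C[C@@H](O[Si](C)(C)C(C)(C)C)C[C@@H](O[Si](C)(C)C(C)(C)C)C[C@@H](O[Si](CC)(CC)CC)CCCCCCCCCCCCCCO[Si](CC)(CC)CC | intermediate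
12 | (15S,17R,19R)-17,19-bis(tert-butyldimethylsilyloxy)-15-(triethylsilyloxy)icosanal | C[C@@H](O[Si](C)(C)C(C)(C)C)C[C@@H](O[Si](C)(C)C(C)(C)C)C[C@@H](O[Si](CC)(CC)CC)CCCCCCCCCCCCCC=O | intermediate
13 | allyl tert-butyldimethylsilyl ether | C=CCO[Si](C)(C)C(C)(C)C | starting material
14 | (Z)-[3-(tert-butyldimethylsilyloxy)allyl]lithium | [Li]C/C=C\O[Si](C)(C)C(C)(C)C | intermediate (not isolated)
15 | (Z)-tributyl[3-(tert-butyldimethylsilyloxy)prop-2-en-1-yl]stannane | CCCC[Sn](CCCC)(CCCC)C/C=C\O[Si](C)(C)C(C)(C)C | intermediate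
16 | (2R,15S,17R,19R)-17,19-bis(tert-butyldimethylsilyloxy)-2-chloro-15-(triethylsilyloxy)icosanal | C[C@@H](O[Si](C)(C)C(C)(C)C)C[C@@H](O[Si](C)(C)C(C)(C)C)C[C@@H](O[Si](CC)(CC)CC)CCCCCCCCCCCC[C@@H](Cl)C=O | intermediate (not isolated)
17 | (3R,4S,5R,18S,20R,22R)-3,20,22-tris(tert-butyldimethylsilyloxy)-5-chloro-18-(triethylsilyloxy)tricos-1-en-4-ol | C[C@@H](O[Si](C)(C)C(C)(C)C)C[C@@H](O[Si](C)(C)C(C)(C)C)C[C@@H](O[Si](CC)(CC)CC)CCCCCCCCCCCC[C@@H](Cl)[C@@H](O)[C@H](O[Si](C)(C)C(C)(C)C)C=C | intermediate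
18 | acryloyl chloride | C=CC(=O)Cl | starting material
19 | (3R,4S,5R,18S,20R,22R)-3,20,22-tris(tert-butyldimethylsilyloxy)-5-chloro-18-(triethylsilyloxy)tricos-1-en-4-yl acrylate | C[C@@H](O[Si](C)(C)C(C)(C)C)C[C@@H](O[Si](C)(C)C(C)(C)C)C[C@@H](O[Si](CC)(CC)CC)CCCCCCCCCCCC[C@@H](Cl)[C@@H](OC(=O)C=C)[C@H](O[Si](C)(C)C(C)(C)C)C=C | intermediate
20 | (5R,6S)-5-(tert-butyldimethylsilyloxy)-6-[(1R,14S,16R,18R)-16,18-bis(tert-butyldimethylsilyloxy)-1-chloro-14-(triethylsilyloxy)nonadecyl]-5,6-dihydro-2H-pyran-2-one | C[C@@H](O[Si](C)(C)C(C)(C)C)C[C@@H](O[Si](C)(C)C(C)(C)C)C[C@@H](O[Si](CC)(CC)CC)CCCCCCCCCCCC[C@@H](Cl)[C@H]1OC(=O)C=C[C@H]1O[Si](C)(C)C(C)(C)C | intermediate (not isolated)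
21 | (5R,6S)-5-(tert-butyldimethylsilyloxy)-6-[(1R,14S,16S,18R)-16,18-bis(tert-butyldimethylsilyloxy)-1-chloro-14-hydroxynonadecyl]-5,6-dihydro-2H-pyran-2-one | C[C@@H](O[Si](C)(C)C(C)(C)C)C[C@@H](O[Si](C)(C)C(C)(C)C)C[C@@H](O)CCCCCCCCCCCC[C@@H](Cl)[C@H]1OC(=O)C=C[C@H]1O[Si](C)(C)C(C)(C)C | intermediate
22 | sodium C19-alkoxide of 21 | C[C@@H](O[Si](C)(C)C(C)(C)C)C[C@@H](O[Si](C)(C)C(C)(C)C)C[C@@H](O[Na])CCCCCCCCCCCC[C@@H](Cl)[C@H]1OC(=O)C=C[C@H]1O[Si](C)(C)C(C)(C)C | intermediate (not isolated)
23 | (2Z,4R,5S,6R,19S,21S,23R)-4,21,23-tris(tert-butyldimethylsilyloxy)-6-chloro-5-(sodiooxy)tetracos-2-en-19-olide | C[C@@H](O[Si](C)(C)C(C)(C)C)C[C@@H](O[Si](C)(C)C(C)(C)C)C[C@@H]1CCCCCCCCCCCC[C@@H](Cl)[C@@H](O[Na])[C@H](O[Si](C)(C)C(C)(C)C)/C=C\C(=O)O1 | intermediate (not isolated)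
24 | (2Z,4R,5R,6S,19S,21S,23R)-4,21,23-tris(tert-butyldimethylsilyloxy)-5,6-epoxytetracos-2-en-19-olide | C[C@@H](O[Si](C)(C)C(C)(C)C)C[C@@H](O[Si](C)(C)C(C)(C)C)C[C@@H]1CCCCCCCCCCCC[C@@H]2O[C@H]2[C@H](O[Si](C)(C)C(C)(C)C)/C=C\C(=O)O1 | intermediate
25 | (2Z,4R,5S,6S,19S,21R,23R)-5,6-epoxy-4,21,23-trihydroxytetracos-2-en-19-olide (CNP0461152.1) | C[C@@H](O)C[C@@H](O)C[C@@H]1CCCCCCCCCCCC[C@@H]2O[C@H]2[C@H](O)/C=C\C(=O)O1 | target

## Step count and risks

Total steps: 13. Longest linear sequence: 12 (steps 1–7 and 9–13; step 8 makes the tin reagent in one step).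

**Most likely to fail, first: step 12.** The alkoxide may oligomerise, deprotonate C4–H with ring-opening to a dienoate, or trigger silyl migration (C4→C5 or C21→C19) before the epoxide closes. The fallback sets out from 21 and forms the two rings in separate operations. K2CO3 in MeOH at 0 °C opens the pyranone intermolecularly and closes the epoxide, giving methyl (2Z,4R,5R,6S,19S,21S,23R)-4,21,23-tris(tert-butyldimethylsilyloxy)-5,6-epoxy-19-hydroxytetracos-2-enoate F1. Me3SnOH in 1,2-dichloroethane at 70 °C then gives (2Z,4R,5R,6S,19S,21S,23R)-4,21,23-tris(tert-butyldimethylsilyloxy)-5,6-epoxy-19-hydroxytetracos-2-enoic acid F2. Yamaguchi macrolactonization (2,4,6-trichlorobenzoyl chloride, Et3N, THF; then DMAP, toluene, high dilution) closes the ring with retention at C19, and the fallback comes back to the route at 24.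

**Second: step 9.** The one-pot sequence may erode the enantiopurity of the chloro aldehyde or give poor syn/anti control with the open-transition-state tin reagent. The fallback sets out from 12, which is chlorinated as before to 16. The C4–C5 bond is then made by an uncatalysed allylboration through a closed chair transition state with 2-[(Z)-3-(tert-butyldimethylsilyloxy)prop-2-en-1-yl]-4,4,5,5-tetramethyl-1,3,2-dioxaborolane F3. F3 is made from lithiated ether 14 and 2-isopropoxy-4,4,5,5-tetramethyl-1,3,2-dioxaborolane. The Z-reagent gives 4,5-syn and Cornforth control gives 5,6-anti; a chiral diol on boron can be substituted to add reagent control. The fallback comes back to the route at 17.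

**Third: step 4.** The β-oxido organolithium may be hard to generate cleanly or may enolise the amide. The fallback sets out from 6. MeMgBr in THF at 0 °C gives (4S)-4,18-bis(triethylsilyloxy)octadecan-2-one F4. Its boron enolate, formed with Et3N and Ipc2BCl (the antipode that attacks the si face of acetaldehyde), adds to acetaldehyde in a reagent-controlled aldol reaction. The minor C23 epimer is separated, and the fallback comes back to the route at 9.

## Further compounds

F1 | step 12 | methyl (2Z,4R,5R,6S,19S,21S,23R)-4,21,23-tris(tert-butyldimethylsilyloxy)-5,6-epoxy-19-hydroxytetracos-2-enoate | C[C@@H](O[Si](C)(C)C(C)(C)C)C[C@@H](O[Si](C)(C)C(C)(C)C)C[C@@H](O)CCCCCCCCCCCC[C@@H]1O[C@H]1[C@H](O[Si](C)(C)C(C)(C)C)/C=C\C(=O)OC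
F2 | step 12 | (2Z,4R,5R,6S,19S,21S,23R)-4,21,23-tris(tert-butyldimethylsilyloxy)-5,6-epoxy-19-hydroxytetracos-2-enoic acid | C[C@@H](O[Si](C)(C)C(C)(C)C)C[C@@H](O[Si](C)(C)C(C)(C)C)C[C@@H](O)CCCCCCCCCCCC[C@@H]1O[C@H]1[C@H](O[Si](C)(C)C(C)(C)C)/C=C\C(=O)O
F3 | step 9 | 2-[(Z)-3-(tert-butyldimethylsilyloxy)prop-2-en-1-yl]-4,4,5,5-tetramethyl-1,3,2-dioxaborolane | CC1(C)OB(C/C=C\O[Si](C)(C)C(C)(C)C)OC1(C)C
F4 | step 4 | (4S)-4,18-bis(triethylsilyloxy)octadecan-2-one | CC(=O)C[C@@H](O[Si](CC)(CC)CC)CCCCCCCCCCCCCCO[Si](CC)(CC)CC
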